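**Assumption (one line):** atoms are labelled with germacrane numbering (C1–C10 ring, C11/C12/C13 lactone, C14 methyl, C15 CH2OH); target = (3R,6R,7R,8R,10S), 4Z, angelate Z. In step 4 the ligand antipode is the one that gives Re-face alkynylation (I take this to be (R,R)-ProPhenol; confirm by Mosher analysis, and use the antipode if the sense is opposite).

## Retrosynthetic overview

1. The 3,10-hemiketal is made last: global desilylation of a ten-membered 10-silyloxy-4Z-en-3-one lets C10–OH add across the ring to C3 (C3 under thermodynamic control).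
2. The ten-membered carbocycle is closed at C3–C4 by an intramolecular Nozaki–Hiyama–Kishi reaction (not RCM, not a C6–C7 allylation); the C3 aldehyde is hidden until then as geraniol's own prenyl alkene.
3. C7–C8 comes from a Zn-Barbier reaction of a 3-(bromomethyl)butenolide (sets C7 and C8 and delivers the α-methylene lactone); Mitsunobu angeloylation then inverts C8.
4. C6 is a carbinol flanked by two propargyl-derived arms: arm B (Red-Al/I2, then Pd/CO lactonisation) becomes the butenolide; arm A (OH-directed trans-hydrostannation/iodination) becomes the 4Z vinyl iodide.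
5. C10 comes from Sharpless epoxidation of geraniol. Ring order: butenolide → α-methylene-γ-lactone → ten-membered carbocycle → THF hemiketal.

## Forward route

### West fragment

**Step 1**
Reactants: 1 but-2-yne-1,4-diol
Product: 2 4-[(tert-butyldimethylsilyl)oxy]but-2-yn-1-ol
Conditions: NaH (1.0 equiv), THF, 0 °C; TBSCl (1.0 equiv), rt
Reagents that add atoms: TBSCl, C[Si](C)(Cl)C(C)(C)C
Why: Monosilylation of a symmetric diol through its mono-sodium alkoxide (McDougal protocol); no stereochemistry.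

**Step 2**
Reactants: 2
Product: 3 (Z)-4-[(tert-butyldimethylsilyl)oxy]-3-iodobut-2-en-1-ol
Conditions: Red-Al, THF, 0 °C → rt; then I2, −78 → 0 °C
Reagents that add atoms: iodine, II
Why: Hydroxyl-directed trans-hydroalumination puts Al on the alkyne carbon distal to the free OH; iodinolysis with retention gives the Z iodide (I cis to CH2OH).

**Step 3**
Reactants: 3
Product: 4 (Z)-4-[(tert-butyldimethylsilyl)oxy]-3-iodobut-2-enal
Conditions: MnO2, CH2Cl2, rt, dark; use at once
Reagents that add atoms: none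
Why: Neutral allylic MnO2 oxidation, so the Z-β-iodoenal geometry is kept.

**Step 4**
Reactants: 4; 5 trimethyl(prop-2-yn-1-yloxy)silane
Product: 6 (4S,5Z)-7-[(tert-butyldimethylsilyl)oxy]-6-iodohept-5-en-2-yne-1,4-diol
Conditions: Me2Zn, (R,R)-ProPhenol (20 mol%), Ph3P=O, PhMe, 4 °C; then citric acid, MeOH (cleaves OTMS)
Reagents that add atoms: none (new atoms come from 5)
Why: Trost Zn-ProPhenol asymmetric alkynylation of an enal; catalyst-controlled Re-face addition sets the C6 carbinol (4S in 6).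

**Step 5**
Reactants: 6
Product: 7 (5S)-3-{[(tert-butyldimethylsilyl)oxy]methyl}-5-(3-hydroxyprop-1-yn-1-yl)furan-2(5H)-one
Conditions: PdCl2(PPh3)2 (5 mol%), CO (1 atm), K2CO3, THF, 25 °C
Reagents that add atoms: carbon monoxide, [C-]#[O+]
Why: Stille-type carbonylative lactonisation: the acyl-Pd from the vinyl iodide is captured by the cis secondary OH to give the butenolide (C12 from CO); C6 is untouched.

**Step 6**
Reactants: 7
Product: 8 (5S)-3-{[(tert-butyldimethylsilyl)oxy]methyl}-5-[(1Z)-3-hydroxy-2-iodoprop-1-en-1-yl]furan-2(5H)-one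
Conditions: [Cp*RuCl]4 (2.5 mol%), Bu3SnH, CH2Cl2, rt; then I2, 0 °C
Reagents that add atoms: iodine, II
Why: OH-directed Ru-catalysed trans-hydrostannation (Fürstner) puts Sn on the alkyne carbon next to the free CH2OH with H trans; iododestannylation with retention gives the Z iodide (I cis to C6), the future 4Z alkene.

**Step 7**
Reactants: 8
Product: 9 (5S)-3-{[(tert-butyldimethylsilyl)oxy]methyl}-5-[(1Z)-3-[(tert-butyldiphenylsilyl)oxy]-2-iodoprop-1-en-1-yl]furan-2(5H)-one
Conditions: TBDPSCl, imidazole, CH2Cl2, 0 °C → rt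
Reagents that add atoms: TBDPSCl, CC(C)(C)[Si](Cl)(c1ccccc1)c1ccccc1
Why: Silylation of the primary allylic alcohol (C15–OH) with a group that survives to the last step.

**Step 8**
Reactants: 9
Product: 10 (5S)-3-(bromomethyl)-5-[(1Z)-3-[(tert-butyldiphenylsilyl)oxy]-2-iodoprop-1-en-1-yl]furan-2(5H)-one
Conditions: Ph3P·Br2, CH2Cl2, 0 °C → rt
Reagents that add atoms: triphenylphosphine dibromide, BrP(Br)(c1ccccc1)(c1ccccc1)c1ccccc1
Why: Direct silyl ether → bromide conversion (oxyphosphonium, then SN2 by bromide); the activated allylic primary TBS ether reacts while the bulky TBDPS ether should be retained.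

### East fragment

**Step 9**
Reactants: 11 geraniol
Product: 12 (2S,3S)-2,3-epoxygeraniol
Conditions: Ti(OiPr)4 (5 mol%), L-(+)-DET (7.5 mol%), t-BuOOH, 4 Å MS, CH2Cl2, −20 °C
Reagents that add atoms: tert-butyl hydroperoxide, CC(C)(C)OO
Why: Sharpless asymmetric epoxidation; L-(+)-tartrate gives the (2S,3S) epoxide, which fixes C10.

**Step 10**
Reactants: 12
Product: 13 (3S)-3,7-dimethyloct-6-ene-1,3-diol
Conditions: Red-Al, THF, 0 °C
Reagents that add atoms: none
Why: Regioselective hydride opening of the 2,3-epoxy alcohol at C2 (intramolecular delivery from the alkoxyaluminate) gives the 1,3-diol; the tertiary C–O bond is untouched.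

**Step 11**
Reactants: 13
Product: 14 (3S)-3,7-dimethyl-1,3-bis(triethylsilyloxy)oct-6-ene
Conditions: TESOTf (2.5 equiv), 2,6-lutidine, CH2Cl2, −78 → 0 °C
Reagents that add atoms: TESOTf, CC[Si](CC)(CC)OS(=O)(=O)C(F)(F)F
Why: Exhaustive silylation; the triflate is needed for the tertiary OH.

**Step 12**
Reactants: 14
Product: 15 (3S)-3,7-dimethyl-3-(triethylsilyloxy)oct-6-enal
Conditions: (COCl)2, DMSO, CH2Cl2, −78 → −40 °C; Et3N
Reagents that add atoms: none
Why: Swern conditions oxidise primary TES ethers directly to aldehydes while the tertiary TES ether survives.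

### Union and endgame

**Step 13**
Reactants: 10; 15
Product: 16 (4R,5S)-4-[(1S,3S)-1-hydroxy-3,7-dimethyl-3-(triethylsilyloxy)oct-6-en-1-yl]-5-[(1Z)-3-[(tert-butyldiphenylsilyl)oxy]-2-iodoprop-1-en-1-yl]-3-methylidenedihydrofuran-2(3H)-one
Conditions: Zn dust, THF/sat. aq. NH4Cl, 0 °C → rt
Reagents that add atoms: none
Why: Barbier SE2' allylation: the allylzinc attacks through C7 on the butenolide face anti to the C6 alkenyl group (6,7-trans, sets C7), and a chair Zimmerman–Traxler transition state with the E-type ring substituent predicts the 7,8-anti adduct (8S); the exo-methylene lactone is formed directly.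

**Step 14**
Reactants: 16; 17 angelic acid, (Z)-2-methylbut-2-enoic acid
Product: 18 (1R,3S)-1-[(2S,3R)-2-[(1Z)-3-[(tert-butyldiphenylsilyl)oxy]-2-iodoprop-1-en-1-yl]-4-methylidene-5-oxooxolan-3-yl]-3,7-dimethyl-3-(triethylsilyloxy)oct-6-en-1-yl (2Z)-2-methylbut-2-enoate
Conditions: PPh3, DIAD, PhMe, 0 °C → rt
Reagents that add atoms: none beyond 17
Why: Mitsunobu esterification; SN2 inversion converts 8S into the natural 8R (8β) angelate under non-basic conditions that avoid angelate → tiglate isomerisation.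

**Step 15**
Reactants: 18
Product: 19 (1R,3S)-1-[(2S,3R)-2-[(1Z)-3-[(tert-butyldiphenylsilyl)oxy]-2-iodoprop-1-en-1-yl]-4-methylidene-5-oxooxolan-3-yl]-3-methyl-6-oxo-3-(triethylsilyloxy)hexyl (2Z)-2-methylbut-2-enoate
Conditions: O3, CH2Cl2/pyridine, Sudan Red 7B end-point, −78 °C; PPh3
Reagents that add atoms: ozone, [O-][O+]=O
Why: Chemoselective ozonolysis: the trialkyl prenyl alkene is far more electron-rich than the acrylate, the angelate or the iodo-alkene, so only it is cleaved, revealing the C3 aldehyde.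

**Step 16**
Reactants: 19
Product: 20 ten-membered carbocycle: (6R,7R,8R,10S)-8-angeloyloxy-3-hydroxy-10-(triethylsilyloxy)-15-[(tert-butyldiphenylsilyl)oxy]germacra-4Z,11(13)-dien-12,6-olide, C3 epimer mixture
Conditions: CrCl2 (10 equiv), NiCl2 (cat.), DMSO/THF, rt, 2 mM, slow addition
Reagents that add atoms: none
Why: Intramolecular Nozaki–Hiyama–Kishi vinylation: the vinyl-Cr(III) forms with retention (C3 ends up cis to C6, so 4Z) and adds only to the aldehyde, tolerating both enoates; the C3 epimers converge in step 17.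

**Step 17**
Reactants: 20
Product: 21 (6R,7R,8R,10S)-8-angeloyloxy-3-oxo-10-(triethylsilyloxy)-15-[(tert-butyldiphenylsilyl)oxy]germacra-4Z,11(13)-dien-12,6-olide
Conditions: Dess–Martin periodinane, NaHCO3, CH2Cl2, 0 °C → rt
Reagents that add atoms: none
Why: Dess–Martin oxidation of the only free hydroxyl to the ring Z-enone; buffered, so no epimerisation or alkene isomerisation is expected.

**Step 18**
Reactants: 21
Product: 22 niveusin B
Conditions: HF·pyridine, pyridine/THF, 0 °C → rt
Reagents that add atoms: none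
Why: Global desilylation frees C10–OH and C15–OH; C10–OH adds across the ring to the C3 ketone (5-exo hemiketalisation) under thermodynamic control, and only the cis-bridged (3R) hemiketal is geometrically possible.

## Compound list

1 | but-2-yne-1,4-diol | OCC#CCO | starting material
2 | 4-[(tert-butyldimethylsilyl)oxy]but-2-yn-1-ol | OCC#CCO[Si](C)(C)C(C)(C)C | intermediate
3 | (Z)-4-[(tert-butyldimethylsilyl)oxy]-3-iodobut-2-en-1-ol | OC/C=C(\I)CO[Si](C)(C)C(C)(C)C | intermediate
4 | (Z)-4-[(tert-butyldimethylsilyl)oxy]-3-iodobut-2-enal | O=C/C=C(\I)CO[Si](C)(C)C(C)(C)C | intermediate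
5 | trimethyl(prop-2-yn-1-yloxy)silane | C#CCO[Si](C)(C)C | starting material
6 | (4S,5Z)-7-[(tert-butyldimethylsilyl)oxy]-6-iodohept-5-en-2-yne-1,4-diol | OCC#C[C@@H](O)/C=C(\I)CO[Si](C)(C)C(C)(C)C | intermediate
7 | (5S)-3-{[(tert-butyldimethylsilyl)oxy]methyl}-5-(3-hydroxyprop-1-yn-1-yl)furan-2(5H)-one | O=C1O[C@H](C#CCO)C=C1CO[Si](C)(C)C(C)(C)C | intermediate
8 | (5S)-3-{[(tert-butyldimethylsilyl)oxy]methyl}-5-[(1Z)-3-hydroxy-2-iodoprop-1-en-1-yl]furan-2(5H)-one | O=C1O[C@H](/C=C(\I)CO)C=C1CO[Si](C)(C)C(C)(C)C | intermediate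
9 | (5S)-3-{[(tert-butyldimethylsilyl)oxy]methyl}-5-[(1Z)-3-[(tert-butyldiphenylsilyl)oxy]-2-iodoprop-1-en-1-yl]furan-2(5H)-one | O=C1O[C@H](/C=C(\I)CO[Si](c2ccccc2)(c2ccccc2)C(C)(C)C)C=C1CO[Si](C)(C)C(C)(C)C | intermediate
10 | (5S)-3-(bromomethyl)-5-[(1Z)-3-[(tert-butyldiphenylsilyl)oxy]-2-iodoprop-1-en-1-yl]furan-2(5H)-one | O=C1O[C@H](/C=C(\I)CO[Si](c2ccccc2)(c2ccccc2)C(C)(C)C)C=C1CBr | intermediate
11 | geraniol | CC(C)=CCC/C(C)=C/CO | starting material
12 | (2S,3S)-2,3-epoxygeraniol | CC(C)=CCC[C@]1(C)O[C@H]1CO | intermediate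
13 | (3S)-3,7-dimethyloct-6-ene-1,3-diol | CC(C)=CCC[C@@](C)(CCO)O | intermediate
14 | (3S)-3,7-dimethyl-1,3-bis(triethylsilyloxy)oct-6-ene | CC(C)=CCC[C@@](C)(CCO[Si](CC)(CC)CC)O[Si](CC)(CC)CC | intermediate
15 | (3S)-3,7-dimethyl-3-(triethylsilyloxy)oct-6-enal | CC(C)=CCC[C@@](C)(CC=O)O[Si](CC)(CC)CC | intermediate
16 | Barbier adduct, 6,7-trans lactone, (7R,8S,10S), 8-OH | C=C1C(=O)O[C@H](/C=C(\I)CO[Si](c2ccccc2)(c2ccccc2)C(C)(C)C)[C@H]1[C@@H](O)C[C@](C)(CCC=C(C)C)O[Si](CC)(CC)CC | intermediate
17 | angelic acid, (Z)-2-methylbut-2-enoic acid | C/C=C(/C)C(=O)O | starting material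
18 | 8R angelate of 16 (C8 inverted) | C=C1C(=O)O[C@H](/C=C(\I)CO[Si](c2ccccc2)(c2ccccc2)C(C)(C)C)[C@H]1[C@H](OC(=O)/C(C)=C\C)C[C@](C)(CCC=C(C)C)O[Si](CC)(CC)CC | intermediate
19 | C3 aldehyde from 18 | C=C1C(=O)O[C@H](/C=C(\I)CO[Si](c2ccccc2)(c2ccccc2)C(C)(C)C)[C@H]1[C@H](OC(=O)/C(C)=C\C)C[C@](C)(CCC=O)O[Si](CC)(CC)CC | intermediate
20 | ten-membered 3-hydroxy carbocycle (6R,7R,8R,10S; C3 mixture) | C=C1C(=O)O[C@@H]2/C=C(/CO[Si](c3ccccc3)(c3ccccc3)C(C)(C)C)C(O)CC[C@@](C)(C[C@@H](OC(=O)/C(C)=C\C)[C@@H]12)O[Si](CC)(CC)CC | intermediate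
21 | ten-membered 4Z-en-3-one (6R,7R,8R,10S) | C=C1C(=O)O[C@@H]2/C=C(/CO[Si](c3ccccc3)(c3ccccc3)C(C)(C)C)C(=O)CC[C@@](C)(C[C@@H](OC(=O)/C(C)=C\C)[C@@H]12)O[Si](CC)(CC)CC | intermediate
22 | niveusin B | C=C1C(=O)O[C@@H]2/C=C(/CO)[C@@]3(O)CC[C@@](C)(C[C@@H](OC(=O)/C(C)=C\C)[C@@H]12)O3 | target

## Totals and risks

Total steps: 18. Longest linear sequence: 14 (steps 1–8, then 13–18).

Three steps most likely to fail:

1. **Step 16 (NHK closure of the ten-membered ring).** Risks are oligomerisation and β-silyloxy elimination from the vinyl-chromium. Fallback: swap the order of the two C–C bond formations. Join C3–C4 first by an intermolecular NHK of iodide 9 with a C3-aldehyde East fragment, then close the ring at C7–C8 by a CrCl2-mediated intramolecular Barbier reaction of the bromobutenolide onto the C8 aldehyde.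

2. **Step 14 (Mitsunobu inversion at hindered C8).** It may eliminate, and it relies on the anti (8S) outcome of step 13. Fallback: drop the SN2 inversion. Oxidise C8–OH to the ketone, reduce under reagent control (e.g. CBS) to the 8β-alcohol, and acylate with retention using angelic acid under Yamaguchi conditions; if step 13 gives the 8R alcohol directly, only the Yamaguchi acylation is needed.

3. **Step 15 (chemoselective ozonolysis next to a vinyl iodide and two enoates).** Fallback: give up the prenyl mask. Cleave the alkene at the stage of 14 (O3, then NaBH4), carry C3 as a PMB ether through steps 13–14, and reveal the aldehyde with DDQ then Dess–Martin just before the NHK.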